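**Plan**

Numbering used throughout: oxolane O1, C2 (aryl), C3 (CH2OH), C4 (spiro carbon), C5 (side chain); the dienone is ring B, its MeO-bearing arm is Ca(OMe)=CbH, the other arm is CcH=CdH.
Retrosynthesis: ring B is opened at Cc=Cd (dehydrogenation) and at Ca=Cb (aldol) to a C4-formyl, C4-(4-methoxy-3-oxobutyl) oxolane. The oxolane is then cut at C2–C3 together with a 1,2-shift of C5 (Prins–pinacol transform) into a vanillin silyl ether and an acyclic (Z)-allylic 1,2-diol. The diol is cut at the aryl ether C–O bond (epoxide opening) and at the carbinol–olefin C–C bond (Nozaki–Hiyama–Kishi).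
Forward: chain assembly (steps 1–11), oxolane with the quaternary carbon (step 13), ring B by aldol condensation (step 14) and dehydrogenation (step 15), desilylation (step 16).
Stereochemistry: Sharpless epoxidation sets C5 and, after SN2 opening, the threo aryloxy carbon. C5 and the (Z)-olefin geometry (trans-hydroalumination/iodination) are relayed to C3 and C4 in the chair Prins–pinacol step. C2 is set by equilibration trans to C3.
Enabling feature: C4 carries a vinylic CH of ring B (a latent formyl group) and lies β to O1. The oxolane is therefore a 3-acyloxolane retron in which C2(aryl)–O1 is an aldehyde-derived oxocarbenium ion and C3–C4 an olefin.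

Key step: step 13

Remark: the carbinol epimer ratio of step 9 is taken to be immaterial, because that carbon becomes the formyl carbon in step 13; the expected Felkin epimer is the one drawn. TBDPS = tert-butyldiphenylsilyl, TIPS = triisopropylsilyl.

**Route**

Step 1
Reactants: 1 (Z)-but-2-ene-1,4-diol
Product: 2 (Z)-4-(TBDPS-oxy)but-2-en-1-ol
Conditions: NaH (1.0 equiv), THF, 0 °C; TBDPSCl (1.0 equiv), rt
Reagents that add atoms: tert-butyl(chloro)diphenylsilane (TBDPSCl), CC(C)(C)[Si](Cl)(c1ccccc1)c1ccccc1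
Why: Monosilylation of a symmetric diol through its sparingly soluble monosodium alkoxide should give mainly the mono ether.

Step 2
Reactants: 2 (Z)-4-(TBDPS-oxy)but-2-en-1-ol
Product: 3 [(2S,3R)-3-(TBDPS-oxymethyl)oxiran-2-yl]methanol (cis-epoxy alcohol)
Conditions: Ti(OiPr)4, L-(+)-diisopropyl tartrate, t-BuOOH, 4 Å MS, CH2Cl2, −20 °C
Reagents that add atoms: tert-butyl hydroperoxide, CC(C)(C)OO
Why: Sharpless asymmetric epoxidation of a (Z)-allylic alcohol; the titanium L-(+)-tartrate complex delivers oxygen to one olefin face and so sets both epoxide carbons (the future C5 and, after inversion in step 11, the aryloxy carbon).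

Step 3
Reactants: 3 cis-epoxy alcohol
Product: 4 (2R,3R)-3-(TBDPS-oxymethyl)oxirane-2-carbaldehyde (cis)
Conditions: Dess–Martin periodinane, pyridine, CH2Cl2, 0 °C → rt; used crude
Reagents that add atoms: none
Why: Dess–Martin oxidation under buffered, non-basic conditions should give the cis-epoxy aldehyde without epimerization at its α-carbon.

Step 4
Reactants: 5 methyl 4-methoxy-3-oxobutanoate; 6 4-chlorobut-2-yn-1-ol
Product: 7 methyl 6-hydroxy-2-(methoxyacetyl)hex-4-ynoate (racemic)
Conditions: K2CO3, NaI (cat.), acetone, reflux; 5 in excess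
Reagents that add atoms: none
Why: C-alkylation of the β-keto ester enolate with a propargylic chloride (acetoacetic ester synthesis); excess keto ester should suppress dialkylation.

Step 5
Reactants: 7 methyl 6-hydroxy-2-(methoxyacetyl)hex-4-ynoate
Product: 8 7-hydroxy-1-methoxyhept-5-yn-2-one
Conditions: LiCl, H2O, DMSO, 130 °C
Reagents that add atoms: none
Why: Krapcho dealkoxycarbonylation of the β-keto ester should leave the methoxymethyl ketone; the only stereocenter is removed.

Step 6
Reactants: 8 7-hydroxy-1-methoxyhept-5-yn-2-one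
Product: 9 5-[2-(methoxymethyl)-1,3-dioxolan-2-yl]pent-2-yn-1-ol
Conditions: HOCH2CH2OH, p-TsOH·H2O (cat.), benzene, reflux, Dean–Stark
Reagents that add atoms: ethylene glycol, OCCO
Why: Acid-catalysed dioxolane formation masks the ketone against the hydride and organochromium reagents of steps 7 and 9.

Step 7
Reactants: 9 5-[2-(methoxymethyl)-1,3-dioxolan-2-yl]pent-2-yn-1-ol
Product: 10 (Z)-3-iodo-5-[2-(methoxymethyl)-1,3-dioxolan-2-yl]pent-2-en-1-ol
Conditions: NaAlH2(OCH2CH2OMe)2 (Red-Al), THF, 0 °C → rt; EtOAc; then I2, −78 °C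
Reagents that add atoms: iodine, II
Why: Hydroxyl-directed trans-hydroalumination of the propargylic alcohol places aluminium on the distal carbon and iodinolysis proceeds with retention, so iodine should end cis to CH2OH.

Step 8
Reactants: 10 (Z)-iodo allylic alcohol
Product: 11 TBDPS ether of 10 (alkenyl iodide)
Conditions: TBDPSCl, imidazole, CH2Cl2, rt
Reagents that add atoms: tert-butyl(chloro)diphenylsilane (TBDPSCl), CC(C)(C)[Si](Cl)(c1ccccc1)c1ccccc1
Why: Standard imidazole-mediated silylation of a primary alcohol.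

Step 9
Reactants: 4 cis-epoxy aldehyde; 11 alkenyl iodide
Product: 12 epoxy allylic alcohol (carbinol S, Felkin epimer drawn; oxirane 2S,3R; olefin with the carbinol carbon cis to CH2OTBDPS)
Conditions: CrCl2 (4 equiv), NiCl2 (1 mol %), DMSO/THF, rt
Reagents that add atoms: none
Why: Nozaki–Hiyama–Kishi coupling; the alkenylchromium reagent forms with retention of olefin geometry and adds chemoselectively to the aldehyde under non-basic conditions that spare the epoxide, with Felkin–Anh addition anti to the epoxide C–O bond expected to favour the drawn epimer.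

Step 10
Reactants: 13 4-(3-hydroxypropyl)-2-methoxyphenol (dihydroconiferyl alcohol)
Product: 14 4-[3-(TBDPS-oxy)propyl]-2-methoxyphenol
Conditions: TBDPSCl (1.05 equiv), imidazole, CH2Cl2, 0 °C
Reagents that add atoms: tert-butyl(chloro)diphenylsilane (TBDPSCl), CC(C)(C)[Si](Cl)(c1ccccc1)c1ccccc1
Why: A bulky silyl chloride at low temperature should silylate the unhindered primary alcohol in preference to the hydrogen-bonded ortho-methoxyphenol.

Step 11
Reactants: 12 epoxy allylic alcohol; 14 silyl-protected phenol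
Product: 15 (2S,3S,4S,5Z)-1,7-bis(TBDPS-oxy)-2-{4-[3-(TBDPS-oxy)propyl]-2-methoxyphenoxy}-5-{2-[2-(methoxymethyl)-1,3-dioxolan-2-yl]ethyl}hept-5-ene-3,4-diol
Conditions: Ti(OiPr)4 (1.5 equiv, premixed with 14, i-PrOH stripped), 14 (3 equiv), toluene, 50 °C
Reagents that add atoms: none
Why: Titanium-mediated opening of a 2,3-epoxy alcohol; chelation of the epoxy alkoxide directs the aryloxide to the distal epoxide carbon with inversion, which should turn the cis-epoxide into the threo aryl ether and expose the 1,2-diol needed for step 13.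

Step 12
Reactants: 16 vanillin
Product: 17 3-methoxy-4-(TIPS-oxy)benzaldehyde
Conditions: TIPSCl, imidazole, DMF, rt
Reagents that add atoms: chlorotri(propan-2-yl)silane (TIPSCl), CC(C)[Si](Cl)(C(C)C)C(C)C
Why: Standard phenol silylation; the TIPS ether keeps the ring electron-rich yet inert to the Lewis acid of step 13.

Step 13
Reactants: 15 allylic anti-1,2-diol; 17 3-methoxy-4-(TIPS-oxy)benzaldehyde
Product: 20 4-formyl oxolane (aryl trans to CH2OTBDPS; CH2OTBDPS cis to formyl and side chain), via dioxolane acetal 18 (not isolated), via all-cis aldehyde epimer 19 (not isolated)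
Conditions: 17 (1.5 equiv), BF3·OEt2 (3 equiv), MgSO4, CH2Cl2, −55 → −20 °C; then 0 °C until the C2 epimers have equilibrated
Reagents that add atoms: none
Why: BF3-promoted condensation gives acetal 18, which ionizes at the allylic C–O bond to the (E)-aryl oxocarbenium ion on O1; the trisubstituted olefin attacks it in a chair transition state (Prins step, forming the C2–C3 bond) and the tertiary cation at C4 is quenched by 1,2-shift of C5 from the carbinol carbon to C4 (pinacol step, carbinol → formyl), the closest known reaction type being the Prins–pinacol synthesis of 3-acyl- and 3-formyloxolanes from allylic 1,2-diols and aldehydes. The tetrahydropyranyl cation closes 6-endo-trig and the oxolane arises from it by ring contraction, so no 5-endo closure is needed. C5 (side chain equatorial in the chair) controls C3 and C4: the (Z)-olefin from step 7 places CH2OTBDPS axial and therefore cis to the side chain, and C5 migrates with retention to the face of C4 that it already occupies, which puts the formyl group cis and the ketal-bearing arm trans to the side chain. C2 is formed cis to C3 under kinetic control (19) and should then equilibrate at 0 °C, by reversible ionization of the electron-rich benzylic C2–O1 bond, to the 2,3-trans isomer 20 that the target requires. The step needs ring contraction to outrun 1,2-hydride shift and the stepwise 2-oxonia-Cope/aldol path, and the ketal to stay closed until the cation is consumed; the alkyl-stabilized tertiary cation and the low temperature should secure this, and the carbinol stereocenter from step 9 is destroyed here.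

Step 14
Reactants: 20 4-formyl oxolane
Product: 22 spiro 2-methoxycyclohex-2-enone (tetrasilyl ether), via keto aldehyde 21 (not isolated)
Conditions: PPTS, acetone/H2O, 55 °C; then pyrrolidine, AcOH, toluene, 60 °C
Reagents that add atoms: water, O
Why: Acidic transketalization unmasks the methoxymethyl ketone, and amine-catalysed intramolecular aldol condensation onto the non-enolizable formyl group can only close the six-membered ring through the MeO-bearing carbon; the quaternary carbon of step 13 becomes the spiro carbon unchanged, with the MeO arm on the face of the side chain.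

Step 15
Reactants: 22 spiro enone
Product: 24 tetrasilyl ether of the target (spiro dienone), via silyl dienol ether 23 (not isolated)
Conditions: Me3SiOTf, Et3N, CH2Cl2, 0 °C; then Pd(OAc)2 (1.1 equiv), MeCN, rt
Reagents that add atoms: none
Why: Saegusa–Ito dehydrogenation; the ketone has a single enolizable position, so the cross-conjugated silyl dienol ether forms regioselectively and palladium diacetate should introduce the Cc=Cd double bond.

Step 16
Reactants: 24 tetrasilyl ether of the target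
Product: 25 CNP0252711.1
Conditions: Bu4NF, AcOH (1:1), THF, 0 °C → rt
Reagents that add atoms: none
Why: Buffered fluoride should cleave the aryl TIPS ether and the three primary TBDPS ethers without exposing the dienone or the p-hydroxybenzylic ether to free base; no stereocenter is touched.

**Compound list**

1 | (Z)-but-2-ene-1,4-diol | OC/C=C\CO | starting material
2 | (Z)-4-(TBDPS-oxy)but-2-en-1-ol | OC/C=C\CO[Si](c1ccccc1)(c1ccccc1)C(C)(C)C | intermediate
3 | [(2S,3R)-3-(TBDPS-oxymethyl)oxiran-2-yl]methanol | OC[C@@H]1O[C@@H]1CO[Si](c1ccccc1)(c1ccccc1)C(C)(C)C | intermediate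
4 | (2R,3R)-3-(TBDPS-oxymethyl)oxirane-2-carbaldehyde | O=C[C@@H]1O[C@@H]1CO[Si](c1ccccc1)(c1ccccc1)C(C)(C)C | intermediate
5 | methyl 4-methoxy-3-oxobutanoate | COCC(=O)CC(=O)OC | starting material
6 | 4-chlorobut-2-yn-1-ol | OCC#CCCl | starting material
7 | methyl 6-hydroxy-2-(methoxyacetyl)hex-4-ynoate (racemic) | COCC(=O)C(CC#CCO)C(=O)OC | intermediate
8 | 7-hydroxy-1-methoxyhept-5-yn-2-one | COCC(=O)CCC#CCO | intermediate
9 | 5-[2-(methoxymethyl)-1,3-dioxolan-2-yl]pent-2-yn-1-ol | COCC1(CCC#CCO)OCCO1 | intermediate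
10 | (Z)-3-iodo-5-[2-(methoxymethyl)-1,3-dioxolan-2-yl]pent-2-en-1-ol | COCC1(CC/C(I)=C/CO)OCCO1 | intermediate
11 | TBDPS ether of 10 | COCC1(CC/C(I)=C/CO[Si](c2ccccc2)(c2ccccc2)C(C)(C)C)OCCO1 | intermediate
12 | (1S,2Z)-4-(TBDPS-oxy)-1-[(2S,3R)-3-(TBDPS-oxymethyl)oxiran-2-yl]-2-{2-[2-(methoxymethyl)-1,3-dioxolan-2-yl]ethyl}but-2-en-1-ol | CC(C)(C)[Si](c1ccccc1)(c1ccccc1)OC[C@H]1O[C@H]1[C@@H](O)/C(CCC1(COC)OCCO1)=C\CO[Si](c1ccccc1)(c1ccccc1)C(C)(C)C | intermediate
13 | 4-(3-hydroxypropyl)-2-methoxyphenol | COc1cc(CCCO)ccc1O | starting material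
14 | 4-[3-(TBDPS-oxy)propyl]-2-methoxyphenol | COc1cc(CCCO[Si](c2ccccc2)(c2ccccc2)C(C)(C)C)ccc1O | intermediate
15 | (2S,3S,4S,5Z)-1,7-bis(TBDPS-oxy)-2-{4-[3-(TBDPS-oxy)propyl]-2-methoxyphenoxy}-5-{2-[2-(methoxymethyl)-1,3-dioxolan-2-yl]ethyl}hept-5-ene-3,4-diol | CC(C)(C)[Si](c1ccccc1)(c1ccccc1)OC[C@H](Oc1ccc(CCCO[Si](c2ccccc2)(c2ccccc2)C(C)(C)C)cc1OC)[C@@H](O)[C@@H](O)/C(CCC1(COC)OCCO1)=C\CO[Si](c1ccccc1)(c1ccccc1)C(C)(C)C | intermediate
16 | vanillin | COc1cc(C=O)ccc1O | starting material
17 | 3-methoxy-4-(TIPS-oxy)benzaldehyde | COc1cc(C=O)ccc1O[Si](C(C)C)(C(C)C)C(C)C | intermediate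
18 | 2-[3-methoxy-4-(TIPS-oxy)phenyl]-1,3-dioxolane spanning the two carbinol oxygens of 15 (both epimers at the acetal carbon) | CC(C)(C)[Si](c1ccccc1)(c1ccccc1)OC[C@H](Oc1ccc(CCCO[Si](c2ccccc2)(c2ccccc2)C(C)(C)C)cc1OC)[C@H]1OC(c2ccc(O[Si](C(C)C)(C(C)C)C(C)C)c(OC)c2)O[C@H]1/C(CCC1(COC)OCCO1)=C\CO[Si](c1ccccc1)(c1ccccc1)C(C)(C)C | intermediate
19 | C2 epimer of 20 (aryl, CH2OTBDPS, formyl and side chain all on one ring face) | O=C[C@]1(CCC2(COC)OCCO2)[C@H](CO[Si](c2ccccc2)(c2ccccc2)C(C)(C)C)[C@H](c2ccc(O[Si](C(C)C)(C(C)C)C(C)C)c(OC)c2)O[C@@H]1[C@H](CO[Si](c1ccccc1)(c1ccccc1)C(C)(C)C)Oc1ccc(CCCO[Si](c2ccccc2)(c2ccccc2)C(C)(C)C)cc1OC | intermediate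
20 | (2S,3R,4R,5S)-2-[3-methoxy-4-(TIPS-oxy)phenyl]-3-(TBDPS-oxymethyl)-4-{2-[2-(methoxymethyl)-1,3-dioxolan-2-yl]ethyl}-5-[(1S)-2-(TBDPS-oxy)-1-{4-[3-(TBDPS-oxy)propyl]-2-methoxyphenoxy}ethyl]oxolane-4-carbaldehyde (plan numbering) | O=C[C@]1(CCC2(COC)OCCO2)[C@H](CO[Si](c2ccccc2)(c2ccccc2)C(C)(C)C)[C@@H](c2ccc(O[Si](C(C)C)(C(C)C)C(C)C)c(OC)c2)O[C@@H]1[C@H](CO[Si](c1ccccc1)(c1ccccc1)C(C)(C)C)Oc1ccc(CCCO[Si](c2ccccc2)(c2ccccc2)C(C)(C)C)cc1OC | intermediate
21 | 20 with the dioxolane replaced by the free ketone (4-methoxy-3-oxobutyl arm) | O=C[C@]1(CCC(=O)COC)[C@H](CO[Si](c2ccccc2)(c2ccccc2)C(C)(C)C)[C@@H](c2ccc(O[Si](C(C)C)(C(C)C)C(C)C)c(OC)c2)O[C@@H]1[C@H](CO[Si](c1ccccc1)(c1ccccc1)C(C)(C)C)Oc1ccc(CCCO[Si](c2ccccc2)(c2ccccc2)C(C)(C)C)cc1OC | intermediate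
22 | 24 with the Cc–Cd bond of ring B saturated (spiro 2-methoxycyclohex-2-enone) | COC1=C[C@]2(CCC1=O)[C@H](CO[Si](c1ccccc1)(c1ccccc1)C(C)(C)C)[C@@H](c1ccc(O[Si](C(C)C)(C(C)C)C(C)C)c(OC)c1)O[C@@H]2[C@H](CO[Si](c1ccccc1)(c1ccccc1)C(C)(C)C)Oc1ccc(CCCO[Si](c2ccccc2)(c2ccccc2)C(C)(C)C)cc1OC | intermediate
23 | trimethylsilyl dienol ether of 22 (C=C between the carbonyl carbon and Cd) | COC1=C[C@]2(CC=C1O[Si](C)(C)C)[C@H](CO[Si](c1ccccc1)(c1ccccc1)C(C)(C)C)[C@@H](c1ccc(O[Si](C(C)C)(C(C)C)C(C)C)c(OC)c1)O[C@@H]2[C@H](CO[Si](c1ccccc1)(c1ccccc1)C(C)(C)C)Oc1ccc(CCCO[Si](c2ccccc2)(c2ccccc2)C(C)(C)C)cc1OC | intermediate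
24 | target with the phenol as TIPS ether and the three primary alcohols as TBDPS ethers | COC1=C[C@]2(C=CC1=O)[C@H](CO[Si](c1ccccc1)(c1ccccc1)C(C)(C)C)[C@@H](c1ccc(O[Si](C(C)C)(C(C)C)C(C)C)c(OC)c1)O[C@@H]2[C@H](CO[Si](c1ccccc1)(c1ccccc1)C(C)(C)C)Oc1ccc(CCCO[Si](c2ccccc2)(c2ccccc2)C(C)(C)C)cc1OC | intermediate
25 | CNP0252711.1: (1S,3S,4R,5S)-1-{(1S)-2-hydroxy-1-[4-(3-hydroxypropyl)-2-methoxyphenoxy]ethyl}-3-(4-hydroxy-3-methoxyphenyl)-4-(hydroxymethyl)-7-methoxy-2-oxaspiro[4.5]deca-6,9-dien-8-one | COC1=C[C@]2(C=CC1=O)[C@H](CO)[C@@H](c1ccc(O)c(OC)c1)O[C@@H]2[C@H](CO)Oc1ccc(CCCO)cc1OC | target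

**Count and risks**

Total step count: 16. Longest linear sequence: 11 steps (steps 4, 5, 6, 7, 8, 9, 11, 13, 14, 15, 16).

Step 13. What may go wrong: the tertiary cation may be diverted by 1,2-hydride shift to a pyranone, by capture through the ketal oxygen, or by the stepwise 2-oxonia-Cope/aldol path with loss of the olefin-geometry relay. Ring contraction may also stall at the congested quaternary carbon, and the C2 equilibration may remain incomplete. Fallback (the quaternary carbon is made after ring closure by Robinson-type spiroannulation instead of in the cationic step): it sets out from 4. Addition of the lithium acetylide of commercial tert-butyldiphenyl(prop-2-ynyloxy)silane (n-BuLi, THF, −78 °C) should give the propargylic alcohol F1. Semihydrogenation (H2, Pd/CaCO3 poisoned with Pb(OAc)2, quinoline) should give the (Z)-allylic alcohol F2. Opening with 14 as in step 11 should give the diol F3. Prins–pinacol condensation with 17 under the conditions of step 13, now without ketal and without quaternary carbon, followed by C2 equilibration, should give the enolizable 4-formyl oxolane F4. Pyrrolidine-catalysed Michael addition of F4 to 1-methoxybut-3-en-2-one should occur on the C4 face opposite to the cis substituents at C3 and C5 and give keto aldehyde 21, so the route is rejoined at 21, which closes to 22 as in step 14.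

Step 11. What may go wrong: attack of the aryloxide at the carbinol-side epoxide carbon, transfer of isopropoxide from titanium, or no opening next to the bulky silyloxymethyl group. Fallback (regiocontrol by an ester instead of titanium chelation, with the aryl ether made before fragment coupling): it sets out from 4. Oxidative esterification (N-iodosuccinimide, K2CO3, MeOH) should give the methyl cis-glycidate F5. Cs2CO3-mediated opening with 14 at the β-carbon should give the threo α-hydroxy-β-aryloxy ester F6. Et3SiOTf/2,6-lutidine should give the triethylsilyl ether F7, and iBu2AlH at −78 °C the aldehyde F8. Nozaki–Hiyama–Kishi coupling with 11 should give the mono-protected diol F9, and HF·pyridine should remove the triethylsilyl group and return to 15.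

Step 15. What may go wrong: slow β-hydride elimination beside the congested spiro carbon, hydrolysis of the silyl dienol ether back to 22, or palladium-induced oxidation of the electron-rich arenes. Fallback (selenoxide syn-elimination instead of palladium dehydrogenation): it sets out from 22. LiN(SiMe3)2 then PhSeCl (THF, −78 °C) should give the α′-phenylselanyl ketone F10, and oxidation with H2O2/pyridine at 0 °C should trigger syn-elimination and return to 24.

Further compounds
F1 | step 13 | (1S)-4-(TBDPS-oxy)-1-[(2S,3R)-3-(TBDPS-oxymethyl)oxiran-2-yl]but-2-yn-1-ol | CC(C)(C)[Si](c1ccccc1)(c1ccccc1)OC[C@H]1O[C@H]1[C@@H](O)C#CCO[Si](c1ccccc1)(c1ccccc1)C(C)(C)C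
F2 | step 13 | (1S,2Z)-4-(TBDPS-oxy)-1-[(2S,3R)-3-(TBDPS-oxymethyl)oxiran-2-yl]but-2-en-1-ol | CC(C)(C)[Si](c1ccccc1)(c1ccccc1)OC[C@H]1O[C@H]1[C@@H](O)/C=C\CO[Si](c1ccccc1)(c1ccccc1)C(C)(C)C
F3 | step 13 | analogue of 15 without the ketal-bearing arm (disubstituted (Z)-olefin) | CC(C)(C)[Si](c1ccccc1)(c1ccccc1)OC[C@H](Oc1ccc(CCCO[Si](c2ccccc2)(c2ccccc2)C(C)(C)C)cc1OC)[C@@H](O)[C@@H](O)/C=C\CO[Si](c1ccccc1)(c1ccccc1)C(C)(C)C
F4 | step 13 | analogue of 20 with hydrogen at C4 in place of the ketal-bearing arm (C4 epimers) | O=CC1[C@H](CO[Si](c2ccccc2)(c2ccccc2)C(C)(C)C)[C@@H](c2ccc(O[Si](C(C)C)(C(C)C)C(C)C)c(OC)c2)O[C@@H]1[C@H](CO[Si](c1ccccc1)(c1ccccc1)C(C)(C)C)Oc1ccc(CCCO[Si](c2ccccc2)(c2ccccc2)C(C)(C)C)cc1OC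
F5 | step 11 | methyl cis-3-(TBDPS-oxymethyl)oxirane-2-carboxylate (configuration of 4) | COC(=O)[C@@H]1O[C@@H]1CO[Si](c1ccccc1)(c1ccccc1)C(C)(C)C
F6 | step 11 | methyl threo-2-hydroxy-3-aryloxy-4-(TBDPS-oxy)butanoate (aryl as in 14) | COC(=O)[C@H](O)[C@H](CO[Si](c1ccccc1)(c1ccccc1)C(C)(C)C)Oc1ccc(CCCO[Si](c2ccccc2)(c2ccccc2)C(C)(C)C)cc1OC
F7 | step 11 | triethylsilyl ether of F6 | COC(=O)[C@H](O[Si](CC)(CC)CC)[C@H](CO[Si](c1ccccc1)(c1ccccc1)C(C)(C)C)Oc1ccc(CCCO[Si](c2ccccc2)(c2ccccc2)C(C)(C)C)cc1OC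
F8 | step 11 | threo-3-aryloxy-4-(TBDPS-oxy)-2-(triethylsilyloxy)butanal | O=C[C@H](O[Si](CC)(CC)CC)[C@H](CO[Si](c1ccccc1)(c1ccccc1)C(C)(C)C)Oc1ccc(CCCO[Si](c2ccccc2)(c2ccccc2)C(C)(C)C)cc1OC
F9 | step 11 | 15 with its C3 hydroxyl (heptene numbering) as triethylsilyl ether | CC(C)(C)[Si](c1ccccc1)(c1ccccc1)OC[C@H](Oc1ccc(CCCO[Si](c2ccccc2)(c2ccccc2)C(C)(C)C)cc1OC)[C@@H](O[Si](CC)(CC)CC)[C@@H](O)/C(CCC1(COC)OCCO1)=C\CO[Si](c1ccccc1)(c1ccccc1)C(C)(C)C
F10 | step 15 | 22 bearing a phenylselanyl group on the CH2 next to the ketone (epimers) | COC1=C[C@]2(CC([Se]c3ccccc3)C1=O)[C@H](CO[Si](c1ccccc1)(c1ccccc1)C(C)(C)C)[C@@H](c1ccc(O[Si](C(C)C)(C(C)C)C(C)C)c(OC)c1)O[C@@H]2[C@H](CO[Si](c1ccccc1)(c1ccccc1)C(C)(C)C)Oc1ccc(CCCO[Si](c2ccccc2)(c2ccccc2)C(C)(C)C)cc1OC
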